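**Retrosynthetic overview**

- Structural feature: a heptane chain C1 (catechol ring) to C7 (4-hydroxyphenyl ring) with one stereocenter, C3 (OAc). The unit C3–C4–C5–C6=C7 is a γ,δ-unsaturated carbonyl pattern once C3 is an ester carbon, and its (E)-alkene is conjugated to the 4-hydroxyphenyl ring.
- Last skeletal disconnection, C2–C3: catalytic enantioselective addition of a mixed (2-arylethyl)(trimethylsilylmethyl)zinc, made from the protected 3,4-dihydroxystyrene, to the C3 aldehyde sets (R)-C3.
- Key disconnection, C4–C5: orthoester Claisen rearrangement of a racemic 1-arylprop-2-en-1-ol with triethyl orthoacetate gives the C3 ester and the (E)-C6=C7 styrene in one operation.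
- No ring is formed; both arenes are bought as hydroxybenzaldehydes. All three phenols travel as tert-butyldimethylsilyl ethers and are released last, after acetylation of C3–OH.

Key step: step 3

Remark: TBS = tert-butyldimethylsilyl. C3 is read as (R) from the SMILES, because the C2 arm outranks the C4 arm at the first point of difference (arene ipso carbon C,C,C against alkene carbon C6 C,C,H).

**Route**

Step 1
Reactants: 1 4-hydroxybenzaldehyde
Product: 2 4-(tert-butyldimethylsilyloxy)benzaldehyde
Conditions: TBSCl (1.2 equiv), imidazole (2.5 equiv), DMF, rt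
Reagents that add atoms: tert-butyldimethylsilyl chloride, CC(C)(C)[Si](C)(C)Cl
Why: Imidazole-promoted O-silylation masks the acidic phenol so that the Grignard, hydride and organozinc reagents used later are not quenched.

Step 2
Reactants: 2 4-(tert-butyldimethylsilyloxy)benzaldehyde; 3 vinylmagnesium bromide
Product: 4 rac-1-[4-(tert-butyldimethylsilyloxy)phenyl]prop-2-en-1-ol
Conditions: 3 (1.2 equiv), THF, −78 → 0 °C; sat. aq. NH4Cl; purified on Et3N-deactivated silica or used crude
Reagents that add atoms: vinylmagnesium bromide (3), C=C[Mg]Br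
Why: Grignard 1,2-addition to a non-enolisable aryl aldehyde gives the secondary allylic alcohol, and the racemate suffices because this carbinol centre becomes sp2 in step 3.

Step 3
Reactants: 4 rac-1-[4-(tert-butyldimethylsilyloxy)phenyl]prop-2-en-1-ol; 5 triethyl orthoacetate
Product: 8 ethyl (E)-5-[4-(tert-butyldimethylsilyloxy)phenyl]pent-4-enoate, via mixed orthoester 6 (not isolated), via ketene acetal 7 (not isolated)
Conditions: 5 (6 equiv), EtCO2H (5 mol %), 138 °C, EtOH distilled off
Reagents that add atoms: triethyl orthoacetate (5), CCOC(C)(OCC)OCC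
Why: Propionic acid catalyses exchange of alcohol 4 into the orthoester to give mixed orthoester 6, which loses ethanol to the allyl ketene acetal 7; 7 then undergoes a concerted suprafacial [3,3]-sigmatropic shift that joins the orthoacetate methyl carbon (C4) to the vinyl terminus (C5) while the benzylic C–O bond breaks. This is the Johnson–Claisen (orthoester Claisen) rearrangement, well established for secondary 1-arylallyl alcohols. No ring is closed and no stereocenter is created, since the carbinol carbon of racemic 4 becomes the sp2 carbon C7. The selectivity needed is (E) geometry at C6=C7, secured by the chair transition state in which the aryl group on the carbinol carbon sits pseudo-equatorial to avoid a 1,3-diaxial clash with the ethoxy group of the ketene acetal. The driving force is the new ester C=O together with the aryl-conjugated alkene, and removal of ethanol pulls the two pre-equilibria forward. Only a weak carboxylic acid is present, so the electron-rich benzylic C–O bond should not ionise and the aryl silyl ether should survive.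

Step 4
Reactants: 8 ethyl (E)-5-[4-(tert-butyldimethylsilyloxy)phenyl]pent-4-enoate
Product: 10 (E)-5-[4-(tert-butyldimethylsilyloxy)phenyl]pent-4-enal, via aluminium hemiacetal 9 (not isolated)
Conditions: i-Bu2AlH (1.1 equiv), CH2Cl2, −78 °C; then aq. potassium sodium tartrate (KNaC4H4O6), rt
Reagents that add atoms: none
Why: Partial ester reduction with i-Bu2AlH stops at the tetrahedral aluminium hemiacetal 9, which is stable at −78 °C and releases the aldehyde only on work-up; the styrene and aryl silyl ether are inert.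

Step 5
Reactants: 11 3,4-dihydroxybenzaldehyde
Product: 12 3,4-bis(tert-butyldimethylsilyloxy)benzaldehyde
Conditions: TBSCl (2.4 equiv), imidazole (5 equiv), DMF, rt
Reagents that add atoms: tert-butyldimethylsilyl chloride, CC(C)(C)[Si](C)(C)Cl
Why: Imidazole-promoted bis-O-silylation protects the catechol against the ylide, borane and organometallic reagents and against air oxidation.

Step 6
Reactants: 12 3,4-bis(tert-butyldimethylsilyloxy)benzaldehyde; 13 methyltriphenylphosphonium bromide
Product: 14 3,4-bis(tert-butyldimethylsilyloxy)styrene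
Conditions: 13 (1.3 equiv), n-BuLi (1.2 equiv), THF, 0 °C; then 12, 0 °C → rt
Reagents that add atoms: methyltriphenylphosphonium bromide (13), C[P+](c1ccccc1)(c1ccccc1)c1ccccc1.[Br-]
Why: Wittig methylenation of a non-enolisable aldehyde with the non-stabilised ylide is reliable, and keeping the phosphonium salt in excess leaves no free base to attack the aryl silyl ethers.

Step 7
Reactants: 14 3,4-bis(tert-butyldimethylsilyloxy)styrene
Product: 16 2-[3,4-bis(tert-butyldimethylsilyloxy)phenyl]ethanol, via alkylborane 15 (not isolated)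
Conditions: 9-BBN (1.2 equiv), THF, 0 °C → rt; then 30% H2O2, pH 7 phosphate buffer (NaH2PO4/Na2HPO4), EtOH, 0 °C → rt
Reagents that add atoms: hydrogen peroxide, OO
Why: Hydroboration–oxidation with the bulky 9-BBN places boron, and then oxygen, on the terminal carbon of the styrene (anti-Markovnikov), and the buffered peroxide oxidation avoids the hydroxide that would cleave the aryl silyl ethers.

Step 8
Reactants: 16 2-[3,4-bis(tert-butyldimethylsilyloxy)phenyl]ethanol
Product: 17 4-(2-iodoethyl)-1,2-bis(tert-butyldimethylsilyloxy)benzene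
Conditions: Ph3P (1.3 equiv), imidazole (1.5 equiv), I2 (1.3 equiv), CH2Cl2, 0 °C → rt
Reagents that add atoms: iodine, II
Why: Appel-type iodination converts the primary alcohol through its alkoxyphosphonium salt into the primary iodide by SN2 displacement under near-neutral conditions that leave the silyl ethers alone.

Step 9
Reactants: 17 4-(2-iodoethyl)-1,2-bis(tert-butyldimethylsilyloxy)benzene
Product: 19 {2-[3,4-bis(tert-butyldimethylsilyloxy)phenyl]ethyl}[(trimethylsilyl)methyl]zinc, via alkylzinc iodide 18 (not isolated)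
Conditions: Zn dust (3 equiv, activated with BrCH2CH2Br 5 mol % and Me3SiCl 3 mol %), THF, 40 °C; solution decanted from excess Zn; Me3SiCH2Li (1.0 equiv, pentane), −78 → 0 °C; volatiles removed in vacuo; residue extracted into toluene and filtered from LiI under argon; used at once
Reagents that add atoms: zinc, [Zn]; (trimethylsilyl)methyllithium, [Li]C[Si](C)(C)C
Why: Direct insertion of activated zinc into the primary C–I bond gives alkylzinc iodide 18, and transmetalation with one equivalent of (trimethylsilyl)methyllithium replaces iodide by a trimethylsilylmethyl group that is not transferred to aldehydes (mixed diorganozinc with a non-transferable ligand), so every arylethyl group made is available for C3.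

Step 10
Reactants: 10 (E)-5-[4-(tert-butyldimethylsilyloxy)phenyl]pent-4-enal; 19 {2-[3,4-bis(tert-butyldimethylsilyloxy)phenyl]ethyl}[(trimethylsilyl)methyl]zinc
Product: 20 (3R,6E)-1-[3,4-bis(tert-butyldimethylsilyloxy)phenyl]-7-[4-(tert-butyldimethylsilyloxy)phenyl]hept-6-en-3-ol
Conditions: 19 (1.5 equiv), Ti(OiPr)4 (2 equiv), (1R,2R)-N,N′-(cyclohexane-1,2-diyl)bis(trifluoromethanesulfonamide) (8 mol %), toluene, −20 °C; sat. aq. NH4Cl
Reagents that add atoms: {2-[3,4-bis(tert-butyldimethylsilyloxy)phenyl]ethyl}[(trimethylsilyl)methyl]zinc (19), C[Si](C)(C)C[Zn]CCc1ccc(O[Si](C)(C)C(C)(C)C)c(O[Si](C)(C)C(C)(C)C)c1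
Why: This is the titanium/chiral bis-sulfonamide-catalysed enantioselective addition of a diorganozinc to an aldehyde, in which the mixed reagent transfers only its arylethyl group; the (1R,2R) ligand directs alkyl transfer to the Si face of aldehydes, which here corresponds to (R)-C3 because the incoming arylethyl group outranks the C4 chain.

Step 11
Reactants: 20 (3R,6E)-1-[3,4-bis(tert-butyldimethylsilyloxy)phenyl]-7-[4-(tert-butyldimethylsilyloxy)phenyl]hept-6-en-3-ol
Product: 21 (3R,6E)-1-[3,4-bis(tert-butyldimethylsilyloxy)phenyl]-7-[4-(tert-butyldimethylsilyloxy)phenyl]hept-6-en-3-yl acetate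
Conditions: Ac2O (2 equiv), pyridine (4 equiv), DMAP (10 mol %), CH2Cl2, 0 °C → rt
Reagents that add atoms: acetic anhydride, CC(=O)OC(C)=O
Why: DMAP-catalysed O-acylation of the only free hydroxyl proceeds without breaking the C3–O bond, so the (R) configuration is retained.

Step 12
Reactants: 21 (3R,6E)-1-[3,4-bis(tert-butyldimethylsilyloxy)phenyl]-7-[4-(tert-butyldimethylsilyloxy)phenyl]hept-6-en-3-yl acetate
Product: 22 (3R,6E)-1-(3,4-dihydroxyphenyl)-7-(4-hydroxyphenyl)hept-6-en-3-yl acetate (CID49831947)
Conditions: Bu4NF (3.6 equiv), AcOH (4 equiv), THF, 0 °C → rt, under argon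
Reagents that add atoms: none
Why: Fluoride-mediated desilylation cleaves aryl silyl ethers readily, and the acetic acid buffer keeps the phenols protonated so that the secondary acetate is not transesterified and the catechol is not oxidised.

**Compound list**

1 | 4-hydroxybenzaldehyde | O=Cc1ccc(O)cc1 | starting material
2 | 4-(tert-butyldimethylsilyloxy)benzaldehyde | O=Cc1ccc(O[Si](C)(C)C(C)(C)C)cc1 | intermediate
3 | vinylmagnesium bromide | C=C[Mg]Br | starting material
4 | rac-1-[4-(tert-butyldimethylsilyloxy)phenyl]prop-2-en-1-ol | C=CC(O)c1ccc(O[Si](C)(C)C(C)(C)C)cc1 | intermediate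
5 | triethyl orthoacetate | CCOC(C)(OCC)OCC | starting material
6 | 1,1-diethoxy-1-{1-[4-(tert-butyldimethylsilyloxy)phenyl]prop-2-enyloxy}ethane (mixed orthoester) | CCOC(C)(OCC)OC(C=C)c1ccc(O[Si](C)(C)C(C)(C)C)cc1 | intermediate
7 | 1-ethoxy-1-{1-[4-(tert-butyldimethylsilyloxy)phenyl]prop-2-enyloxy}ethene (ketene acetal) | C=C(OCC)OC(C=C)c1ccc(O[Si](C)(C)C(C)(C)C)cc1 | intermediate
8 | ethyl (E)-5-[4-(tert-butyldimethylsilyloxy)phenyl]pent-4-enoate | CCOC(=O)CC/C=C/c1ccc(O[Si](C)(C)C(C)(C)C)cc1 | intermediate
9 | diisobutylaluminium (E)-1-ethoxy-5-[4-(tert-butyldimethylsilyloxy)phenyl]pent-4-en-1-olate (aluminium hemiacetal) | CCOC(CC/C=C/c1ccc(O[Si](C)(C)C(C)(C)C)cc1)O[Al](CC(C)C)CC(C)C | intermediate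
10 | (E)-5-[4-(tert-butyldimethylsilyloxy)phenyl]pent-4-enal | O=CCC/C=C/c1ccc(O[Si](C)(C)C(C)(C)C)cc1 | intermediate
11 | 3,4-dihydroxybenzaldehyde | O=Cc1ccc(O)c(O)c1 | starting material
12 | 3,4-bis(tert-butyldimethylsilyloxy)benzaldehyde | O=Cc1ccc(O[Si](C)(C)C(C)(C)C)c(O[Si](C)(C)C(C)(C)C)c1 | intermediate
13 | methyltriphenylphosphonium bromide | C[P+](c1ccccc1)(c1ccccc1)c1ccccc1.[Br-] | starting material
14 | 3,4-bis(tert-butyldimethylsilyloxy)styrene | C=Cc1ccc(O[Si](C)(C)C(C)(C)C)c(O[Si](C)(C)C(C)(C)C)c1 | intermediate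
15 | 9-{2-[3,4-bis(tert-butyldimethylsilyloxy)phenyl]ethyl}-9-borabicyclo[3.3.1]nonane (alkylborane) | CC(C)(C)[Si](C)(C)Oc1ccc(CCB2C3CCCC2CCC3)cc1O[Si](C)(C)C(C)(C)C | intermediate
16 | 2-[3,4-bis(tert-butyldimethylsilyloxy)phenyl]ethanol | OCCc1ccc(O[Si](C)(C)C(C)(C)C)c(O[Si](C)(C)C(C)(C)C)c1 | intermediate
17 | 4-(2-iodoethyl)-1,2-bis(tert-butyldimethylsilyloxy)benzene | ICCc1ccc(O[Si](C)(C)C(C)(C)C)c(O[Si](C)(C)C(C)(C)C)c1 | intermediate
18 | {2-[3,4-bis(tert-butyldimethylsilyloxy)phenyl]ethyl}zinc iodide (alkylzinc iodide) | I[Zn]CCc1ccc(O[Si](C)(C)C(C)(C)C)c(O[Si](C)(C)C(C)(C)C)c1 | intermediate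
19 | {2-[3,4-bis(tert-butyldimethylsilyloxy)phenyl]ethyl}[(trimethylsilyl)methyl]zinc | C[Si](C)(C)C[Zn]CCc1ccc(O[Si](C)(C)C(C)(C)C)c(O[Si](C)(C)C(C)(C)C)c1 | intermediate
20 | (3R,6E)-1-[3,4-bis(tert-butyldimethylsilyloxy)phenyl]-7-[4-(tert-butyldimethylsilyloxy)phenyl]hept-6-en-3-ol | O[C@H](CC/C=C/c1ccc(O[Si](C)(C)C(C)(C)C)cc1)CCc1ccc(O[Si](C)(C)C(C)(C)C)c(O[Si](C)(C)C(C)(C)C)c1 | intermediate
21 | (3R,6E)-1-[3,4-bis(tert-butyldimethylsilyloxy)phenyl]-7-[4-(tert-butyldimethylsilyloxy)phenyl]hept-6-en-3-yl acetate | CC(=O)O[C@H](CC/C=C/c1ccc(O[Si](C)(C)C(C)(C)C)cc1)CCc1ccc(O[Si](C)(C)C(C)(C)C)c(O[Si](C)(C)C(C)(C)C)c1 | intermediate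
22 | (3R,6E)-1-(3,4-dihydroxyphenyl)-7-(4-hydroxyphenyl)hept-6-en-3-yl acetate | CC(=O)O[C@H](CC/C=C/c1ccc(O)cc1)CCc1ccc(O)c(O)c1 | target

**Step count**

Total steps: 12. Longest linear sequence: 8 (steps 5, 6, 7, 8, 9, 10, 11, 12); the other branch (steps 1, 2, 3, 4) joins at step 10.

**Steps most likely to fail**

1. Step 10. The catalyst may discriminate poorly between the faces of an α-unbranched aliphatic aldehyde, and lithium iodide carried over from step 9 may open an uncatalysed, unselective addition pathway. The sense of induction should be confirmed on 20 by Mosher ester analysis before continuing.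
Fallback, from 10 back to 20: aldehyde 10 would be treated with dimethylsulfonium methylide (Me3S+ I−, n-BuLi, THF, 0 °C; Corey–Chaykovsky) to give racemic 2-[(E)-4-(4-tert-butyldimethylsilyloxyphenyl)but-3-enyl]oxirane F1. Jacobsen hydrolytic kinetic resolution follows, with 0.55 equiv of water and (R,R)-[N,N′-bis(3,5-di-tert-butylsalicylidene)cyclohexane-1,2-diaminato]cobalt acetate (trivalent cobalt, 0.5 mol %). For an alkyl-substituted terminal epoxide this catalyst enantiomer is expected to hydrolyse the (S)-epoxide faster, leaving (R)-2-[(E)-4-(4-tert-butyldimethylsilyloxyphenyl)but-3-enyl]oxirane F2 beside (S,E)-6-[4-(tert-butyldimethylsilyloxy)phenyl]hex-5-ene-1,2-diol F3, which is separated. In parallel, aldehyde 12 would be reduced (NaBH4, EtOH/THF, 0 °C) to [3,4-bis(tert-butyldimethylsilyloxy)phenyl]methanol F4, converted (Ph3P, N-chlorosuccinimide, THF) into 3,4-bis(tert-butyldimethylsilyloxy)benzyl chloride F5, and then (Mg, Et2O, 0 °C) into 3,4-bis(tert-butyldimethylsilyloxy)benzylmagnesium chloride F6. CuI-catalysed opening of F2 by F6 at the terminal epoxide carbon (THF, −30 °C) forms C1–C2 without touching the C3–O bond and gives 20.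

2. Step 9. Zinc insertion may stall or be accompanied by Wurtz-type homocoupling, the alkyllithium may attack an aryl silyl ether instead of the zinc centre, and lithium iodide may not be removed completely.
Fallback, from 16 back to 19: alcohol 16 would be converted (CBr4, Ph3P, CH2Cl2, 0 °C) into 4-(2-bromoethyl)-1,2-bis(tert-butyldimethylsilyloxy)benzene F7. Magnesium insertion (Mg turnings, Et2O, rt) would give 2-[3,4-bis(tert-butyldimethylsilyloxy)phenyl]ethylmagnesium bromide F8. Transmetalation with ZnCl2 (1.0 equiv, Et2O, 0 °C) would give {2-[3,4-bis(tert-butyldimethylsilyloxy)phenyl]ethyl}zinc chloride F9. Addition of Me3SiCH2MgCl (1.0 equiv), followed by 1,4-dioxane to precipitate the magnesium halides and filtration under argon, would deliver a salt-free solution of 19.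

3. Step 3. Before the ketene acetal forms, the acid may ionise the electron-rich benzylic allylic C–O bond, leading to allylic transposition to a cinnamyl ether or to oligomerisation; partial loss of the aryl silyl group at 138 °C is a lesser risk.
Fallback, from 2 back to 8: aldehyde 2 would be methylenated (Ph3P=CH2 from 13 and n-BuLi, THF, 0 °C) to tert-butyldimethyl(4-vinylphenoxy)silane F10. Olefin cross-metathesis of F10 with ethyl pent-4-enoate (C=CCCC(=O)OCC, 3 equiv) using the second-generation Grubbs catalyst RuCl2(=CHPh)(PCy3)(H2IMes) in CH2Cl2 at 40 °C would give 8 with the thermodynamic (E) preference of styrene cross-metathesis. This avoids the ionisable alcohol altogether.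

**Further compounds**

F1 | step 10 | rac-2-[(E)-4-(4-tert-butyldimethylsilyloxyphenyl)but-3-enyl]oxirane | C1OC1CC/C=C/c1ccc(O[Si](C)(C)C(C)(C)C)cc1
F2 | step 10 | (R)-2-[(E)-4-(4-tert-butyldimethylsilyloxyphenyl)but-3-enyl]oxirane | C1O[C@@H]1CC/C=C/c1ccc(O[Si](C)(C)C(C)(C)C)cc1
F3 | step 10 | (S,E)-6-[4-(tert-butyldimethylsilyloxy)phenyl]hex-5-ene-1,2-diol | OC[C@@H](O)CC/C=C/c1ccc(O[Si](C)(C)C(C)(C)C)cc1
F4 | step 10 | [3,4-bis(tert-butyldimethylsilyloxy)phenyl]methanol | OCc1ccc(O[Si](C)(C)C(C)(C)C)c(O[Si](C)(C)C(C)(C)C)c1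
F5 | step 10 | 3,4-bis(tert-butyldimethylsilyloxy)benzyl chloride | ClCc1ccc(O[Si](C)(C)C(C)(C)C)c(O[Si](C)(C)C(C)(C)C)c1
F6 | step 10 | 3,4-bis(tert-butyldimethylsilyloxy)benzylmagnesium chloride | Cl[Mg]Cc1ccc(O[Si](C)(C)C(C)(C)C)c(O[Si](C)(C)C(C)(C)C)c1
F7 | step 9 | 4-(2-bromoethyl)-1,2-bis(tert-butyldimethylsilyloxy)benzene | BrCCc1ccc(O[Si](C)(C)C(C)(C)C)c(O[Si](C)(C)C(C)(C)C)c1
F8 | step 9 | 2-[3,4-bis(tert-butyldimethylsilyloxy)phenyl]ethylmagnesium bromide | Br[Mg]CCc1ccc(O[Si](C)(C)C(C)(C)C)c(O[Si](C)(C)C(C)(C)C)c1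
F9 | step 9 | {2-[3,4-bis(tert-butyldimethylsilyloxy)phenyl]ethyl}zinc chloride | Cl[Zn]CCc1ccc(O[Si](C)(C)C(C)(C)C)c(O[Si](C)(C)C(C)(C)C)c1
F10 | step 3 | tert-butyldimethyl(4-vinylphenoxy)silane | C=Cc1ccc(O[Si](C)(C)C(C)(C)C)cc1
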